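## The problem

Atoms are numbered as in the germacranolides: C1 ketone, C4 tertiary carbinol, C5=C6 ring alkene with the lactone oxygen on C6, C7=C11 butenolide alkene, C8 senecioate carbon, C10 methyl-bearing carbon, C12 lactone carbonyl, C13 acetoxymethyl.

The target 34 is a ten-membered carbocycle fused at C6–C7 to a Z-γ-alkylidene butenolide. The medium ring and the enol lactone therefore have to be made without a high-dilution ring closure and without strong base or nucleophile once the lactone exists. Three stereocentres must be set: C4 (R), C8 (R) and C10 (S). C8 and C10 are 1,3-related and can control each other (trans on a γ-lactone, which is cis on a cyclohexane through C1). C4 is remote from both, cannot be relayed, and needs its own chiral building block. C10 lies α to the C1 ketone and can epimerize; the tertiary allylic C4 alcohol next to the enol ether ionizes in acid; the senecioate can deconjugate. The two acyl groups therefore go on last, and nothing harsher than buffered fluoride may follow the lactonization. The tetrasubstituted C7=C11 alkene must carry the carboxyl carbon cis to C6 and C13 cis to C8, and this geometry has to survive every carbanion generated at C6. The enabling feature is that the C1 ketone lies 1,6 across the ring from C6. If the C5=C6–O enol lactone is read as an alkyne C5≡C6 plus a cis carboxyl, C1=O and C6 are the two ends of the broken fusion bond of a decalin made of ring A (C1–C6) and ring B (C1, C6–C10).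

## Retrosynthesis

**Acyl groups (34 ⇒ 33 ⇒ 32 ⇒ 31).** The C8–O and C13–O ester bonds are cut first, because neither ester tolerates the bases used earlier. Triol 32 differentiates itself: primary C13–OH, secondary C8–OH, unreactive tertiary C4–OH. It is taken back to tricycle 31, in which O8 and O13 are bridged by one di-tert-butylsilylene and O4 is a triethylsilyl ether, so a single fluoride treatment unveils all three hydroxyls. The forward reactions need only chemoselectivity.

**Enol lactone (31 ⇒ 30 ⇒ 29).** The C6–O lactone bond is cut to give enyne acid 30 and its allyl ester 29. Anti addition of the cis carboxyl across C5≡C6 sets the Z alkylidene and the E ring alkene in one operation. An olefination at C5=C6 would instead have to control geometry on a flexible ring. The acid is released under neutral conditions from the allyl ester.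

**Key disconnection (29 ⇒ 28).** The C1–C6 bond is re-formed on paper. The ten-membered alkynone 29 becomes the decalin dienyl triflate 28, with a C1 tertiary alcohol and a C5 enol triflate on C5=C6. The forward step cleaves a bond, so no medium ring has to be closed. The precursor is two six-membered rings carrying all three stereocentres. The ring holds the C1–C6 bond anti to the C5–O(triflate) bond.

**Ring A (28 ⇒ 27 ⇒ 26 ⇒ 25).** The triflate comes from ketone 27, whose only α-hydrogen is on C6. The ketone comes from alcohol 26, and the C5–C6 bond of 26 is cut as a vinylogous aldol of aldehyde 25. An aldehyde is preferred to a C5 ester for three reasons: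
- it has no α-hydrogen;
- it is far more electrophilic at a neopentyl position;
- its adduct with the C1 alkoxide is a reversible lactol, whereas an ester would be trapped as a spiro-lactone.

**C1–C2 bond (25 ⇒ 24 ⇒ 15 + 21).** The aldehyde is masked as a primary triethylsilyl ether in 24. The C1–C2 bond is cut to ring-B ketone 15 and iodide 21. The C1 configuration is irrelevant because C1 becomes the ketone again in the key step. Ketone 15 is easily enolized at C6, so the nucleophile must be non-basic, which points to an organocerium reagent.

**Ring B (15 ⇒ 14).** The C1–C6 bond of ring B is cut as a vinylogous Claisen closure of the C6 methyl of acrylate 14 onto a C1 Weinreb amide. A cyclohexane-1,3-dione would leave C1 and C7 to be told apart later. Here C7 is already olefinated and C1 arrives as the only ketone.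

**Acrylate and its lock (14 ⇒ 13 ⇒ 12 ⇒ 11 ⇒ 7 + 10).** Every later C6 carbanion is a dienolate in which the C7–C11 bond can rotate. O8 and O13 are therefore tied into a seven-membered silylene (14), which makes the geometry a property of a ring. Diol 13 comes from diacetate 12 by acylative opening of dihydrofuran 11. Dihydrofuran 11 is cut at O–C13 and C7=C11 into α-hydroxy ketone 7 and phosphonoacrylate 10. The five-membered ring formed in this tandem step leaves only one geometry for the tetrasubstituted alkene. An intermolecular olefination of a hindered ketone with a substituted phosphonate would not.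

**α-Hydroxy ketone (7 ⇒ 6 ⇒ 5 ⇒ 4 ⇒ 3 ⇒ 1).** The C8 oxygen and configuration come from lactone acid 1. Its carboxyl becomes the C7 acetyl group of 3. The ketone is masked as the alkene of 4 while the C10 methyl is introduced trans to the C8 substituent (5) and the lactone is opened to Weinreb amide 6. Ozonolysis then returns the ketone under neutral conditions (7), because the γ-hydroxy amide would relactonize in acid.

**C2–C5 fragment (21 ⇒ 20 ⇒ 19 ⇒ 18 ⇒ 17 ⇒ 16).** (R)-Citramalic acid 16 supplies C4 with its methyl and oxygen. Reduction to triol 17 and the 1,2-acetonide 18 single out the C2 hydroxyl for conversion to the iodide (19, 20, 21).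

**Reagent (10 ⇒ 8).** Acrylate 10 is the methylenation product of allyl diethylphosphonoacetate 8.

## Roads not taken

**Alternative 1:** The cut is C6–C7 together with the lactone C6–O bond. In the forward step PdCl2(PPh3)2, CuI and triethylamine couple the Z-enol triflate carbon C7 of the open-chain acid A2 with its terminal alkyne. The cis carboxylic acid then adds 5-exo-dig to C6, giving the bis-silyl ether A1 with the complete bicyclic core.
- Merits: it is convergent, forms the ring and the butenolide in one flask, and leaves only desilylation and two acylations. It would be clearly shorter than the chosen route.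
- Weak points: the ring-closing event must hold a linear C4–C5≡C6–C7 unit inside a ten-membered palladacycle precursor, so oligomerization and alkyne homocoupling compete even at high dilution. The tetrasubstituted enol triflate of A2 must be geometrically pure and carry a free acid. The free C4 propargylic alcohol is exposed to copper acetylide chemistry.
- Comparison: the chosen plan is longer. Against that it sets a unimolecular bond cleavage with no dilution requirement and no competing intermolecular channel.

**Alternative 2:** The cut is C8–C9. CrCl2 with a chiral bis(oxazolinyl)carbazole ligand converts the 2-(bromomethyl)enone of A4 into an allylchromium species. Its γ-carbon adds to the aldehyde on the preformed alkylidene butenolide and gives the ten-membered C8 alcohol A3.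
- Merits: chromium-mediated allylation is a proven way to close germacrane-type rings; the catalyst sets C8; the butenolide needs no late lactonization. In convergence and probably in step count this road is better.
- Weak points: C10 is left as an exocyclic methylene. It must later be reduced to the (S)-methyl group on a flexible ring in the presence of the alkylidene butenolide, with no reliable facial control. The electrophilic formyl butenolide and the bromo enone must both survive divalent chromium. The enol lactone is carried through the whole fragment assembly.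
- Comparison: the chosen plan sets against this that C8 and C10 come from one chiral-pool lactone on rigid rings, and that the sensitive enol lactone appears only five steps from the end.

**Alternative 3:** The cut is C3–C4, made while C1–C6 is cleaved. The potassium alkoxide (KH, 18-crown-6) of the cyclohexane-fused butenolide A6 undergoes anionic oxy-Cope rearrangement and gives, after protonation, the ten-membered keto alkylidene butenolide A5.
- Merits: like the chosen plan it opens the ring by scission of the fusion bond. It also forms a skeletal bond and delivers the enol lactone directly, so triflation, alkyne and silver step are all saved. In step economy after the key step it is better.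
- Weak points: the C4 quaternary stereocentre is created in the rearrangement from a trisubstituted enol ether, so its configuration depends on the chair or boat transition state and on the C1/C6 relative configuration of A6. The C1 alkoxide sits next to C6, which carries the lactone oxygen, so 1,2-acyl migration and β-elimination are open to it. A6 needs a fully substituted, oxygenated C6 that is hard to assemble.
- Comparison: the chosen plan takes C4 intact from citramalic acid, creates no stereocentre in the key step, and gives the alkoxide no nearby acyl group it can reach.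

Key step: step 22

Assumption: the C1 carbinol of 24–28 is drawn as the epimer expected from equatorial attack (OH cis to the C10 methyl); the other epimer would serve equally. C5 and C6 of 26 and C6 of 27 are left undefined because both centres are cleared in steps 20–22.

Step 1
Reactants: 1 (R)-5-oxotetrahydrofuran-2-carboxylic acid
Product: 3 (R)-5-acetyldihydrofuran-2(3H)-one, via acid chloride 2 (not isolated)
Conditions: (COCl)2, DMF (cat.), CH2Cl2, 0 °C to rt; then MeMgBr, Fe(acac)3 (cat.), THF, −78 °C
Reagents that add atoms: methylmagnesium bromide, C[Mg]Br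
Why: Acid chloride formation followed by iron-catalysed acylation of the Grignard reagent should stop at the methyl ketone and leave the lactone alone; no base is present, so the C8 centre is not touched.

Step 2
Reactants: 3 (R)-5-acetyldihydrofuran-2(3H)-one
Product: 4 (R)-5-(prop-1-en-2-yl)dihydrofuran-2(3H)-one
Conditions: Zn, CH2Br2, TiCl4, THF/CH2Cl2, 0 °C to rt
Reagents that add atoms: dibromomethane, BrCBr
Why: Takai–Lombardo methylenation is non-basic and selective for ketones over lactones, so the α-acyloxy ketone should be masked as an alkene without enolization at C8.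

Step 3
Reactants: 4 (R)-5-(prop-1-en-2-yl)dihydrofuran-2(3H)-one
Product: 5 (3S,5R)-3-methyl-5-(prop-1-en-2-yl)dihydrofuran-2(3H)-one
Conditions: LiN(iPr)2, THF, −78 °C; MeI, −78 to −40 °C
Reagents that add atoms: iodomethane, CI
Why: Lactone enolate alkylation; the electrophile should approach anti to the ring substituent on the oxygen-bearing carbon, giving the trans lactone and hence C10 (S) relative to C8 (R).

Step 4
Reactants: 5 (3S,5R)-3-methyl-5-(prop-1-en-2-yl)dihydrofuran-2(3H)-one
Product: 6 (2S,4R)-4-hydroxy-N-methoxy-N,2,5-trimethylhex-5-enamide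
Conditions: MeNH(OMe)·HCl, AlMe3, CH2Cl2, 0 °C to rt; Rochelle salt work-up
Reagents that add atoms: N,O-dimethylhydroxylamine hydrochloride, CNOC.Cl
Why: Aluminium-amide aminolysis of a lactone (Weinreb amide formation) frees the C8 hydroxyl and keeps C1 as an acyl group that does not relactonize under neutral or basic conditions.

Step 5
Reactants: 6 (2S,4R)-4-hydroxy-N-methoxy-N,2,5-trimethylhex-5-enamide
Product: 7 (2S,4R)-4-hydroxy-N-methoxy-N,2-dimethyl-5-oxohexanamide
Conditions: O3, CH2Cl2/MeOH, −78 °C; then Me2S
Reagents that add atoms: ozone, [O-][O+]=O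
Why: Ozonolysis of the 1,1-disubstituted alkene returns the methyl ketone under neutral conditions, which the acid-sensitive γ-hydroxy Weinreb amide and the α-ketol stereocentre tolerate.

Step 6
Reactants: 8 allyl diethylphosphonoacetate
Product: 10 allyl 2-(diethoxyphosphoryl)acrylate, via hydroxymethyl adduct 9 (not isolated)
Conditions: (CH2O)n, piperidine (cat.), toluene, 90 °C; then TsOH (cat.), reflux, Dean–Stark
Reagents that add atoms: paraformaldehyde (as formaldehyde), C=O
Why: Knoevenagel-type hydroxymethylation of the phosphonoacetate and acid-catalysed dehydration give the 2-phosphonoacrylate, a known class of annulation reagent.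

Step 7
Reactants: 7 (2S,4R)-4-hydroxy-N-methoxy-N,2-dimethyl-5-oxohexanamide; 10 allyl 2-(diethoxyphosphoryl)acrylate
Product: 11 allyl (5R)-5-[(2S)-3-(methoxy(methyl)amino)-2-methyl-3-oxopropyl]-4-methyl-2,5-dihydrofuran-3-carboxylate
Conditions: NaH (1.0 equiv), THF, 0 °C; slow addition of 10; 0 °C to rt
Reagents that add atoms: none
Why: Tandem oxa-Michael addition and intramolecular Horner–Wadsworth–Emmons olefination, as known for α-hydroxy ketones with vinylphosphonates and vinylphosphonium salts; the five-membered ring forces C13 cis to C8 and the ester cis to the C6 methyl, and one equivalent of base keeps the ketol as its alkoxide so that C8 should not enolize.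

Step 8
Reactants: 11 dihydrofuran ester
Product: 12 allyl (2E,4R,6S)-4-acetoxy-2-(acetoxymethyl)-7-[methoxy(methyl)amino]-3,6-dimethyl-7-oxohept-2-enoate
Conditions: Ac2O, FeCl3 (cat.), CH2Cl2, 0 °C
Reagents that add atoms: acetic anhydride, CC(=O)OC(C)=O
Why: Lewis-acid acylative cleavage of a cyclic allylic ether; acetate should enter at the primary allylic carbon C13, so the C8–O bond is not broken and both C8 and the alkene geometry are retained.

Step 9
Reactants: 12 diacetate
Product: 13 allyl (2E,4R,6S)-4-hydroxy-2-(hydroxymethyl)-7-[methoxy(methyl)amino]-3,6-dimethyl-7-oxohept-2-enoate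
Conditions: K2CO3 (cat.), allyl alcohol, 0 °C to rt
Reagents that add atoms: none
Why: Base-catalysed transesterification removes both acetates; allyl alcohol as solvent makes exchange at the allyl ester harmless, and a tertiary amide does not lactonize with an alkoxide under these conditions.

Step 10
Reactants: 13 diol
Product: 14 allyl (4R)-2,2-di-tert-butyl-4-[(2S)-3-(methoxy(methyl)amino)-2-methyl-3-oxopropyl]-5-methyl-4,7-dihydro-1,3,2-dioxasilepine-6-carboxylate
Conditions: tBu2Si(OTf)2, 2,6-lutidine, CH2Cl2, 0 °C
Reagents that add atoms: di-tert-butylsilyl bis(trifluoromethanesulfonate), CC(C)(C)[Si](OS(=O)(=O)C(F)(F)F)(OS(=O)(=O)C(F)(F)F)C(C)(C)C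
Why: Silylene formation on a cis-2-ene-1,4-diol gives the known 4,7-dihydro-1,3,2-dioxasilepine ring type; from here the C7=C11 geometry is fixed by a ring.

Step 11
Reactants: 14 silylene Weinreb amide
Product: 15 ring-B ketone (C1 ketone, C6 methylene, C7=C11 alkylidene with the allyl ester cis to C6, O8–Si(tBu)2–O13 bridge, 8R,10S)
Conditions: LiN(iPr)2 (1.2 equiv), THF, −78 to −40 °C; NH4Cl at −78 °C
Reagents that add atoms: none
Why: Vinylogous Claisen (Dieckmann-type) closure: the amide base should remove a proton from the C6 methyl, which is syn to the ester carbonyl, and the γ-carbon attacks the Weinreb amide in a six-membered closure; the chelated tetrahedral intermediate releases the ketone only on quench, so neither C10 nor the new acidic C6 methylene meets base.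

Step 12
Reactants: 16 (R)-citramalic acid
Product: 17 (R)-2-methylbutane-1,2,4-triol
Conditions: BH3·SMe2, B(OMe)3, THF, 0 °C to rt; then MeOH
Reagents that add atoms: none
Why: Borane reduction of both carboxylic acids, as used for malic acid; the tertiary carbinol is not involved.

Step 13
Reactants: 17 (R)-2-methylbutane-1,2,4-triol
Product: 18 2-[(4R)-2,2,4-trimethyl-1,3-dioxolan-4-yl]ethanol
Conditions: 2,2-dimethoxypropane, TsOH (cat.), acetone, rt
Reagents that add atoms: 2,2-dimethoxypropane, COC(C)(C)OC
Why: Thermodynamic acetonide formation should favour the five-membered 1,2-dioxolane over the 1,3-dioxane, leaving the C2 hydroxyl free.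

Step 14
Reactants: 18 acetonide alcohol
Product: 19 (4R)-4-(2-iodoethyl)-2,2,4-trimethyl-1,3-dioxolane
Conditions: I2, PPh3, imidazole, CH2Cl2, 0 °C
Reagents that add atoms: iodine, II
Why: Appel iodination of an unhindered primary alcohol.

Step 15
Reactants: 19 iodo acetonide
Product: 20 (2R)-4-iodo-2-methylbutane-1,2-diol
Conditions: AcOH/H2O (4:1), 40 °C; used at once
Reagents that add atoms: none
Why: Acid hydrolysis of the acetonide; under acid the diol should not cyclize onto the iodide.

Step 16
Reactants: 20 iodo diol
Product: 21 (R)-4-iodo-2-methyl-1,2-bis(triethylsilyloxy)butane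
Conditions: Et3SiOTf (2.3 equiv), 2,6-lutidine, CH2Cl2, −78 to 0 °C
Reagents that add atoms: triethylsilyl trifluoromethanesulfonate, CC[Si](CC)(CC)OS(=O)(=O)C(F)(F)F
Why: Silyl triflate silylates the primary and the tertiary hydroxyl; the primary silyl ether is the latent C5 aldehyde and the tertiary one protects O4 to the end.

Step 17
Reactants: 21 bis-silyl iodide; 15 ring-B ketone
Product: 24 C1 tertiary alcohol of ring B bearing the chain CH2CH2C(CH3)(OSiEt3)CH2OSiEt3, via organolithium 22 (not isolated), via organocerium reagent 23 (not isolated)
Conditions: t-BuLi (2.1 equiv), Et2O/pentane, −78 °C; CeCl3, THF, −78 °C; then 15, −78 °C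
Reagents that add atoms: none
Why: Iodine–lithium exchange and transmetalation give an organocerium reagent, the standard remedy for easily enolized ketones; it should add to C1 without removing the acidic C6 protons or attacking the hindered conjugated ester, from the equatorial side, although the C1 configuration does not matter.

Step 18
Reactants: 24 C1 tertiary alcohol
Product: 25 C5 aldehyde (in equilibrium with its six-membered lactol on O1)
Conditions: (COCl)2, DMSO, CH2Cl2, −78 to −40 °C; then Et3N
Reagents that add atoms: none
Why: Swern conditions convert a primary triethylsilyl ether directly into the aldehyde and leave the tertiary silyl ether, the silylene and the tertiary alcohol untouched.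

Step 19
Reactants: 25 C5 aldehyde
Product: 26 decalin diol (ring A closed; C5 secondary OH, C1 tertiary OH; C5 and C6 configurations undefined)
Conditions: LiN(iPr)2 (2.3 equiv), THF, −78 to −40 °C; NH4Cl
Reagents that add atoms: none
Why: Intramolecular vinylogous aldol reaction: the first equivalent of base stores the aldehyde as its lactolate, the second removes a C6 proton syn to the ester, and the γ-carbon closes the six-membered ring on the non-enolizable aldehyde; the silylene ring keeps the ester cis to C6, and the two new centres are removed later.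

Step 20
Reactants: 26 decalin diol
Product: 27 decalin β-hydroxy ketone (C5 ketone, C1 tertiary OH)
Conditions: Dess–Martin periodinane, NaHCO3, CH2Cl2, 0 °C to rt
Reagents that add atoms: none
Why: Periodinane oxidation of the only oxidizable hydroxyl; neutral buffered conditions should avoid retro-aldol cleavage of the β-hydroxy ketone.

Step 21
Reactants: 27 decalin β-hydroxy ketone
Product: 28 dienyl triflate (8a-hydroxy-octalin: C5 enol triflate on C5=C6, C1 OH, C4 OSiEt3, C7=C11 acrylate with the allyl ester cis to C6, O8–Si(tBu)2–O13 bridge)
Conditions: KN(SiMe3)2 (1.0 equiv), THF, −78 °C; then N-(5-chloro-2-pyridyl)triflimide, −78 °C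
Reagents that add atoms: N-(5-chloro-2-pyridyl)triflimide, FC(F)(F)S(=O)(=O)N(c1ccc(Cl)cn1)S(=O)(=O)C(F)(F)F
Why: Enolate O-triflation: C6–H, α to the ketone and vinylogous to the ester, is far more acidic than the tertiary alcohol, so one equivalent of base should give the extended enolate, which is trapped on the ketone oxygen; C4 has no hydrogen, so only the C5=C6 regioisomer can form.

Step 22
Reactants: 28 dienyl triflate
Product: 29 ten-membered cyclodec-5-ynone (C1 ketone, C5≡C6, exocyclic C7=C11 acrylate with the allyl ester cis to C6, silylene and C4 silyl ether retained)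
Conditions: KN(SiMe3)2 (1.05 equiv), THF, −78 to 0 °C; AcOH quench at −78 °C
Reagents that add atoms: none
Why: The base deprotonates the C1 alcohol; the alkoxide lone pair pushes into the C1–C6 bond, the C5=C6 π bond becomes the in-plane π bond of the alkyne, and triflate leaves from C5, so ketone, alkyne and potassium triflate arise together. This is a Grob-type fragmentation of a β-hydroxy vinyl triflate, closely related to the epoxy-ketone sulfonylhydrazone fragmentation that turns an octalone into cyclodec-5-ynone. The ten-membered ring is not closed by bond formation but opened out of the decalin by scission of the shared bond, so no cyclization mode and no entropic penalty apply. No stereocentre is formed; C4, C8 and C10 are carried over and the C1 configuration is erased. The step needs fragmentation to outrun everything else the alkoxide could do, and ring A secures this: C1 and C4 are cis on the C5=C6 bond, so the C1–C6 bond is held anti-periplanar to the C5–O bond. Lactonization onto the allyl ester would put the C7=C11 bond at a bridgehead of a bicyclo[3.3.1] skeleton, and attack at C5 would need a four-membered ring. The twisted tetrasubstituted diene is relieved as the bond breaks. Only a slight excess of base is used and the quench is cold, because the product ketone has an epimerizable C10.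

Step 23
Reactants: 29 cyclodecynone allyl ester
Product: 30 enyne carboxylic acid
Conditions: Pd(PPh3)4 (cat.), morpholine, THF, 0 °C to rt; pH 4 work-up
Reagents that add atoms: none
Why: Tsuji–Trost deallylation with zerovalent palladium frees the acid under neutral conditions that spare the ketone α-centre, the silyl groups and the enyne.

Step 24
Reactants: 30 enyne carboxylic acid
Product: 31 silyl-protected tricycle with the Z-alkylidene butenolide
Conditions: AgNO3 (10 mol%), acetone, rt, dark
Reagents that add atoms: none
Why: Silver-catalysed 5-exo-dig lactonization of a Z-2-en-4-ynoic acid: the carboxylate adds to C6 anti to the silver-bound alkyne and protodemetalation puts H on C5 trans to oxygen, which gives the Z enol lactone and the E ring alkene; the silylene ring holds the carboxyl next to C6.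

Step 25
Reactants: 31 silyl-protected tricycle
Product: 32 triol (C4, C8, C13 hydroxyls)
Conditions: HF·pyridine, pyridine, THF, 0 °C to rt
Reagents that add atoms: none
Why: Buffered fluoride desilylation removes the silylene and the tertiary triethylsilyl ether in one operation without acid strong enough to ionize the C4 allylic alcohol or base that would open the enol lactone.

Step 26
Reactants: 32 triol
Product: 33 C13 acetate
Conditions: AcCl (1.05 equiv), 2,4,6-collidine, CH2Cl2, −78 °C
Reagents that add atoms: acetyl chloride, CC(Cl)=O
Why: Chemoselective acylation: at low temperature with a hindered base the primary allylic hydroxyl should react well before the secondary one, and the tertiary one not at all.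

Step 27
Reactants: 33 C13 acetate
Product: 34 CNP0186726.1 (target)
Conditions: 3-methylbut-2-enoic acid, DCC, DMAP (cat.), CH2Cl2, 0 °C to rt
Reagents that add atoms: 3-methylbut-2-enoic acid, CC(C)=CC(O)=O
Why: Steglich esterification of the secondary C8 hydroxyl; carbodiimide activation with only catalytic DMAP avoids the ketene pathway that deconjugates senecioyl chloride, and the tertiary C4 hydroxyl stays free.

## Compound list

1 | (R)-5-oxotetrahydrofuran-2-carboxylic acid | OC(=O)[C@H]1CCC(=O)O1 | starting material
2 | (R)-5-oxotetrahydrofuran-2-carbonyl chloride | ClC(=O)[C@H]1CCC(=O)O1 | intermediate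
3 | (R)-5-acetyldihydrofuran-2(3H)-one | CC(=O)[C@H]1CCC(=O)O1 | intermediate
4 | (R)-5-(prop-1-en-2-yl)dihydrofuran-2(3H)-one | CC(=C)[C@H]1CCC(=O)O1 | intermediate
5 | (3S,5R)-3-methyl-5-(prop-1-en-2-yl)dihydrofuran-2(3H)-one | CC(=C)[C@H]1C[C@H](C)C(=O)O1 | intermediate
6 | (2S,4R)-4-hydroxy-N-methoxy-N,2,5-trimethylhex-5-enamide | CON(C)C(=O)[C@@H](C)C[C@@H](O)C(C)=C | intermediate
7 | (2S,4R)-4-hydroxy-N-methoxy-N,2-dimethyl-5-oxohexanamide | CON(C)C(=O)[C@@H](C)C[C@@H](O)C(C)=O | intermediate
8 | allyl diethylphosphonoacetate | C=CCOC(=O)CP(=O)(OCC)OCC | starting material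
9 | allyl 2-(diethoxyphosphoryl)-3-hydroxypropanoate | C=CCOC(=O)C(CO)P(=O)(OCC)OCC | intermediate
10 | allyl 2-(diethoxyphosphoryl)acrylate | C=CCOC(=O)C(=C)P(=O)(OCC)OCC | intermediate
11 | allyl (5R)-5-[(2S)-3-(methoxy(methyl)amino)-2-methyl-3-oxopropyl]-4-methyl-2,5-dihydrofuran-3-carboxylate | C=CCOC(=O)C1=C(C)[C@@H](C[C@H](C)C(=O)N(C)OC)OC1 | intermediate
12 | allyl (2E,4R,6S)-4-acetoxy-2-(acetoxymethyl)-7-[methoxy(methyl)amino]-3,6-dimethyl-7-oxohept-2-enoate (ester cis to the 3-methyl) | C=CCOC(=O)/C(COC(C)=O)=C(\C)[C@H](OC(C)=O)C[C@H](C)C(=O)N(C)OC | intermediate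
13 | allyl (2E,4R,6S)-4-hydroxy-2-(hydroxymethyl)-7-[methoxy(methyl)amino]-3,6-dimethyl-7-oxohept-2-enoate | C=CCOC(=O)/C(CO)=C(\C)[C@H](O)C[C@H](C)C(=O)N(C)OC | intermediate
14 | allyl (4R)-2,2-di-tert-butyl-4-[(2S)-3-(methoxy(methyl)amino)-2-methyl-3-oxopropyl]-5-methyl-4,7-dihydro-1,3,2-dioxasilepine-6-carboxylate | C=CCOC(=O)/C1=C(\C)[C@@H](C[C@H](C)C(=O)N(C)OC)O[Si](C(C)(C)C)(C(C)(C)C)OC1 | intermediate
15 | ring-B ketone: cyclohexanone (C1 ketone, C6 methylene, C10 (S)-methyl, C8 (R)-oxygen) fused through C7=C11 to the 2,2-di-tert-butyl-1,3,2-dioxasilepine, allyl ester on C11 cis to C6 | C=CCOC(=O)/C1=C2\CC(=O)[C@@H](C)C[C@H]2O[Si](C(C)(C)C)(C(C)(C)C)OC1 | intermediate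
16 | (R)-citramalic acid | OC(=O)[C@](C)(O)CC(=O)O | starting material
17 | (R)-2-methylbutane-1,2,4-triol | OC[C@](C)(O)CCO | intermediate
18 | 2-[(4R)-2,2,4-trimethyl-1,3-dioxolan-4-yl]ethanol | C[C@@]1(CCO)COC(C)(C)O1 | intermediate
19 | (4R)-4-(2-iodoethyl)-2,2,4-trimethyl-1,3-dioxolane | C[C@@]1(CCI)COC(C)(C)O1 | intermediate
20 | (2R)-4-iodo-2-methylbutane-1,2-diol | OC[C@](C)(O)CCI | intermediate
21 | (R)-4-iodo-2-methyl-1,2-bis(triethylsilyloxy)butane | CC[Si](CC)(CC)OC[C@](C)(O[Si](CC)(CC)CC)CCI | intermediate
22 | (R)-3-methyl-3,4-bis(triethylsilyloxy)butyllithium | [Li]CC[C@@](C)(O[Si](CC)(CC)CC)CO[Si](CC)(CC)CC | intermediate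
23 | (R)-3-methyl-3,4-bis(triethylsilyloxy)butylcerium dichloride | Cl[Ce](Cl)CC[C@@](C)(O[Si](CC)(CC)CC)CO[Si](CC)(CC)CC | intermediate
24 | C1 tertiary alcohol: 15 with OH and the chain CH2CH2C(CH3)(OSiEt3)CH2OSiEt3 on C1 (OH cis to the C10 methyl; 4R,8R,10S) | C=CCOC(=O)/C1=C2\C[C@](O)(CC[C@@](C)(O[Si](CC)(CC)CC)CO[Si](CC)(CC)CC)[C@@H](C)C[C@H]2O[Si](C(C)(C)C)(C(C)(C)C)OC1 | intermediate
25 | C5 aldehyde: 24 with CHO in place of CH2OSiEt3 | C=CCOC(=O)/C1=C2\C[C@](O)(CC[C@@](C)(O[Si](CC)(CC)CC)C=O)[C@@H](C)C[C@H]2O[Si](C(C)(C)C)(C(C)(C)C)OC1 | intermediate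
26 | decalin diol: ring A (C1–C6) closed, C5 secondary OH, C4 OSiEt3, C1 tertiary OH; C5 and C6 undefined | C=CCOC(=O)/C1=C2\C3C(O)[C@](C)(O[Si](CC)(CC)CC)CC[C@]3(O)[C@@H](C)C[C@H]2O[Si](C(C)(C)C)(C(C)(C)C)OC1 | intermediate
27 | decalin β-hydroxy ketone: 26 with a C5 ketone; C6 undefined | C=CCOC(=O)/C1=C2\C3C(=O)[C@](C)(O[Si](CC)(CC)CC)CC[C@]3(O)[C@@H](C)C[C@H]2O[Si](C(C)(C)C)(C(C)(C)C)OC1 | intermediate
28 | dienyl triflate: 8a-hydroxy-octalin with C5 enol triflate (C5=C6), C1 OH, C4 OSiEt3, C7=C11 acrylate (allyl ester cis to C6), O8–Si(tBu)2–O13 bridge, C10 methyl | O[C@]12CC[C@@](C)(O[Si](CC)(CC)CC)C(OS(=O)(=O)C(F)(F)F)=C1/C(=C(/CO[Si](C(C)(C)C)(C(C)(C)C)O3)C(=O)OCC=C)[C@H]3C[C@@H]2C | intermediate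
29 | ten-membered cyclodec-5-ynone: C1 ketone, C5≡C6, C4 (R) OSiEt3, C10 (S) methyl, exocyclic C7=C11 acrylate allyl ester cis to C6, O8–Si(tBu)2–O13 bridge | C=CCOC(=O)/C1=C2\C#C[C@](C)(O[Si](CC)(CC)CC)CCC(=O)[C@@H](C)C[C@H]2O[Si](C(C)(C)C)(C(C)(C)C)OC1 | intermediate
30 | enyne carboxylic acid: 29 with CO2H in place of the allyl ester | OC(=O)/C1=C2\C#C[C@](C)(O[Si](CC)(CC)CC)CCC(=O)[C@@H](C)C[C@H]2O[Si](C(C)(C)C)(C(C)(C)C)OC1 | intermediate
31 | protected tricycle: Z-alkylidene butenolide of the target skeleton with O8–Si(tBu)2–O13 bridge and C4 OSiEt3 | CC(C)(C)[Si]1(C(C)(C)C)OCC2=C3/C(=C/[C@](C)(O[Si](CC)(CC)CC)CCC(=O)[C@@H](C)C[C@H]3O1)OC2=O | intermediate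
32 | triol: target without the acetyl and senecioyl groups | OCC1=C2/C(=C/[C@](C)(O)CCC(=O)[C@@H](C)C[C@H]2O)OC1=O | intermediate
33 | C13 acetate with free C8 and C4 hydroxyls | CC(=O)OCC1=C2/C(=C/[C@](C)(O)CCC(=O)[C@@H](C)C[C@H]2O)OC1=O | intermediate
34 | CNP0186726.1 (4R,8R,10S) | CC(=O)OCC1=C2/C(=C/[C@](C)(O)CCC(=O)[C@@H](C)C[C@H]2OC(=O)C=C(C)C)OC1=O | target

## Step count and least certain steps

Total: 27 steps. Longest linear sequence: 21 steps (steps 1–5, 7–11 and 17–27 from 1). The citramalate branch (steps 12–16) and the reagent step 6 join it at steps 17 and 7.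

**Step 22 (key step).** The alkoxide may take the triflyl group from the enol oxygen through a six-membered transition state instead of fragmenting. Any excess base may also enolize the product ketone and scramble C10. Fallback: the route leaves at 27 and returns at 29 by the epoxy-ketone fragmentation. 27 is dehydrated (Burgess reagent) to the C1=C6 dienone F1. This is epoxidized nucleophilically (t-BuOOH, DBU) to the epoxy ketone F2. Condensation with TsNHNH2 (AcOH, CH2Cl2) gives the tosylhydrazone F3, which fragments with loss of nitrogen and sulfinate to the same alkynone 29.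

**Step 8.** The acylated oxonium ion may ionize instead of being opened by direct displacement. An allyl cation spanning C13 and C7 could lose the alkene geometry, and cleavage at C8 would invert or scramble that centre. Fallback from 11 to 12: acetyl bromide with ZnBr2 (cat.) opens the ring by bromide displacement at C13 to the acetoxy bromide F4, and CsOAc in DMF replaces the bromide by acetate.

**Step 11.** Deprotonation may occur at C8 or C10 instead of C6, the dienolate may attack through C11, or the C13–O bond may be expelled from the dienolate and open the silylene. Fallback from 14 to 24 with the bond order reversed: organolithium 22 is added to the Weinreb amide of 14 to give the open-chain ketone F5, and ring B is then closed by a vinylogous aldol reaction (KN(SiMe3)2, THF, −78 °C), which gives 24 directly.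

**Step 19.** The dienolate may again eliminate the C13 oxygen, or the amide base may reduce or add to the aldehyde faster than it removes the C6 proton. Fallback from 15 to 26 with ring A closed at C1–C2 instead of C5–C6: Swern oxidation of 21 gives the iodo aldehyde F6. The extended enolate of 15 (LiN(SiMe3)2) adds to it at C6 to give the aldol adduct F7. A samarium Barbier cyclization (SmI2, HMPA, THF) then joins C2 to the C1 ketone and returns 26.

**Step 24.** The carboxylate may add 6-endo to C5 and give the pyranone, or silver may be sequestered by the ketone and silyl ethers so that cyclization stalls. Fallback from 30 to 31: iodolactonization (I2, NaHCO3, MeCN) gives by anti addition the iodoalkylidene butenolide F8. Reduction with Bu3SnH and Pd(PPh3)4 (cat.) replaces iodine by hydrogen with retention.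

## Further compounds

F1 | step 22 | C1=C6 dienone from dehydration of 27 | C=CCOC(=O)/C1=C2\C3=C(CC[C@@](C)(O[Si](CC)(CC)CC)C3=O)[C@@H](C)C[C@H]2O[Si](C(C)(C)C)(C(C)(C)C)OC1
F2 | step 22 | C1–C6 epoxy C5 ketone | C=CCOC(=O)/C1=C2\C34OC3(CC[C@@](C)(O[Si](CC)(CC)CC)C4=O)[C@@H](C)C[C@H]2O[Si](C(C)(C)C)(C(C)(C)C)OC1
F3 | step 22 | tosylhydrazone of F2 | C=CCOC(=O)/C1=C2\C34OC3(CC[C@@](C)(O[Si](CC)(CC)CC)C4=NNS(=O)(=O)c5ccc(C)cc5)[C@@H](C)C[C@H]2O[Si](C(C)(C)C)(C(C)(C)C)OC1
F4 | step 8 | allyl (2Z,4R,6S)-4-acetoxy-2-(bromomethyl)-7-[methoxy(methyl)amino]-3,6-dimethyl-7-oxohept-2-enoate | C=CCOC(=O)/C(CBr)=C(\C)[C@H](OC(C)=O)C[C@H](C)C(=O)N(C)OC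
F5 | step 11 | open-chain C1 ketone from 14 and 22 | C=CCOC(=O)/C1=C(\C)[C@@H](C[C@H](C)C(=O)CC[C@@](C)(O[Si](CC)(CC)CC)CO[Si](CC)(CC)CC)O[Si](C(C)(C)C)(C(C)(C)C)OC1
F6 | step 19 | (R)-4-iodo-2-methyl-2-(triethylsilyloxy)butanal | O=C[C@](C)(O[Si](CC)(CC)CC)CCI
F7 | step 19 | C6 aldol adduct of 15 with F6 (C5 and C6 undefined) | C=CCOC(=O)/C1=C2\C(C(O)[C@](C)(O[Si](CC)(CC)CC)CCI)C(=O)[C@@H](C)C[C@H]2O[Si](C(C)(C)C)(C(C)(C)C)OC1
F8 | step 24 | C5-iodo alkylidene butenolide (iodine trans to the lactone oxygen) | CC(C)(C)[Si]1(C(C)(C)C)OCC2=C3/C(=C(\I)[C@](C)(O[Si](CC)(CC)CC)CCC(=O)[C@@H](C)C[C@H]3O1)OC2=O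
A1 | alternative 1 | bis-silyl ether of the deacylated target with free C4 alcohol | CC(C)(C)[Si](C)(C)OCC1=C2/C(=C/[C@](C)(O)CCC(=O)[C@@H](C)C[C@H]2O[Si](C)(C)C(C)(C)C)OC1=O
A2 | alternative 1 | open-chain Z-enol triflate acid with terminal alkyne | OC(=O)/C(CO[Si](C)(C)C(C)(C)C)=C(\OS(=O)(=O)C(F)(F)F)[C@H](O[Si](C)(C)C(C)(C)C)C[C@H](C)C(=O)CC[C@@](C)(O)C#C
A3 | alternative 2 | ten-membered C8 alcohol with exocyclic methylene at C10 | CC(C)(C)[Si](C)(C)OCC1=C2/C(=C/[C@](C)(O[Si](CC)(CC)CC)CCC(=O)C(=C)C[C@H]2O)OC1=O
A4 | alternative 2 | formyl alkylidene butenolide carrying the 2-(bromomethyl)enone | CC(C)(C)[Si](C)(C)OCC1=C(C=O)/C(=C/[C@](C)(O[Si](CC)(CC)CC)CCC(=O)C(=C)CBr)OC1=O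
A5 | alternative 3 | ten-membered keto alkylidene butenolide with C4 4-methoxybenzyl ether and C8, C13 silyl ethers | CC(C)(C)[Si](C)(C)OCC1=C2/C(=C/[C@](C)(OCc3ccc(OC)cc3)CCC(=O)[C@@H](C)C[C@H]2O[Si](C)(C)C(C)(C)C)OC1=O
A6 | alternative 3 | cyclohexane-fused butenolide with C1 vinyl carbinol and C6 (E)-2-alkoxypropenyl group (C1 and C6 configurations left open) | C=CC1(O)[C@@H](C)C[C@@H](O[Si](C)(C)C(C)(C)C)C2=C(CO[Si](C)(C)C(C)(C)C)C(=O)OC12/C=C(\C)OCc1ccc(OC)cc1
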